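# Synthesis plan for the mixed (S)-3-hydroxybutanoate / 3-phenylpropanoate diester of a hexaoxygenated para-terphenyl (23)

## The problem

Target 23 is a para-terphenyl whose central benzene (ring B) is substituted on every carbon. C1 carries an (S)-3-hydroxybutanoyloxy group, C2 a free hydroxyl, C3 a 4-hydroxyphenyl group (ring A), C4 a 3-phenylpropanoyloxy group, C5 a free hydroxyl and C6 a second 4-hydroxyphenyl group (ring C). Two things must be solved: the crowded ring B with two aryl–aryl bonds and four oxygens, and the distinction between four similar oxygens. The acylated oxygens are para to each other, the free ones are para to each other, and the two acyl groups differ. The only stereocentre is the carbinol carbon of the hydroxybutanoyl chain. It is remote, controls nothing and needs no control, so it is best bought and carried through without breaking a bond at that carbon. The fragile features are the aryl esters next to free phenols (migration or cleavage under base), the tetraoxygenated ring (oxidised to a quinone once its hydroxyls are free) and the beta-hydroxy ester (elimination). The last step must therefore be neutral and release all hydroxyls together. The key step rests on a mapping of ring B: the run C3(aryl)–C4(O)–C5(O)–C6(aryl) is the diene of a 2,5-diaryl-3,4-dioxycyclopentadienone, and C1–C2, each bearing one oxygen, is a vinylene unit. Both partners are symmetric, so ring B can be made by one cycloaddition without any regiochemical question.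

## Retrosynthesis

**23 to 22.** The five benzyl C–O bonds are cut (two outer phenols, two ring-B hydroxyls, the side-chain alcohol). One neutral hydrogenolysis then releases every hydroxyl. Acid- or fluoride-labile groups would need conditions under which esters beside free phenols migrate. In 22 no free hydroxyl sits beside an ester, so the ester positions are locked until the end. The forward reaction must spare two aryl esters.

**22 to 18 and 21, then 18 to 16 and 17.** The two ester C–O bonds are cut one after the other. This leads to hydroquinone 16, which is centrosymmetric and has benzyl ethers on both neighbours of each hydroxyl. The first acylation must stop at one hydroxyl, so the cheap acid chloride 17 is used there and the chiral acid 21 is kept for the second, unambiguous acylation. Acid 21 comes from the chiral-pool ester 19 by O-benzylation (20) and saponification, neither of which touches the stereocentre.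

**16 to 15 to 14.** The two hydroxyls of 16 are the carbonyl oxygens of a para-quinone, and its two benzyloxy groups are the enolic oxygens of that quinone. The cut is a redox change plus two O–benzyl bonds. This device pairs the oxygens para: in 14 the enolic hydroxyls are the only nucleophilic oxygens, so benzylation needs no selectivity, and reduction of 15 then exposes exactly the pair that is to be acylated.

**14 to 11 (through 12 and 13), and 11 to 10.** The cycloaddition delivers the oxygens in ortho pairs (C1/C2 from the dienophile, C4/C5 from the diene), whereas the target needs para pairs. Oxidation of catechol 11 to ortho-quinone 12 turns the two methoxy-bearing carbons into vinylogous ester positions. Two hydrolytic exchanges then pass through para-quinone 13 to 14. Catechol 11 is simply the deprotected form of cyclic carbonate 10.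

**10 to 9 to 6 and 7.** After two hydrogens are added back (10 to 9), the bonds C6–C1 and C2–C3 are cut. The neighbouring option, two aryl–aryl couplings on a finished ring B, would make each bond at a position flanked by two oxygen substituents. Here both aryl-bearing carbons are already in the diene. The forward reaction has three demands:
- dienone 6 must react as a diene with 7;
- the bridged ketone 8 must lose its one-carbon carbonyl bridge;
- diene 9 must be dehydrogenated to 10 without eliminating a ring oxygen.

**6 to 5 to 3 and 4.** The two enol ether O–methyl bonds are cut first. Then the bonds C3–C4 and C5–C6 are cut, which join the two oxalyl carbons of 4 to the two benzylic carbons of ketone 3. The C4–C5 bond comes intact from 4. The forward reaction is a double Claisen condensation followed by etherification, which must place both methyl groups on the oxalyl oxygens.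

**3 to 1 (through 2).** The bond between the ketone carbonyl and one benzylic carbon is cut. Two molecules of acid 1 are joined and keto acid 2 loses its carboxyl group. The aryl–C3 and aryl–C6 bonds of the target are the aryl–CH2 bonds of 1, so no biaryl bond is formed anywhere in the route.

## Roads not taken

**Alternative 1:** The cut runs through ring B at C3–C4 and C6–C1 and divides the quinone core into two identical arylpyruvate halves. In the forward key step two molecules of 4-hydroxyphenylpyruvic acid A2, held as thioesters on a quinone synthetase of the atromentin type, condense twice and the ring is oxidised to atromentin A1.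
- Merits: one operation builds the whole terphenylquinone from one simple acid, without protecting groups and with the para pairing of the oxygens already correct. Exhaustive benzylation of A1 would give 15 directly, so up to 15 this road is about six steps shorter than the chosen one. In step count it is clearly better.
- Weak points: an active multidomain enzyme with its cofactors must be produced and kept working on a preparative scale. A1 is poorly soluble. Four acidic hydroxyls of two kinds must then be alkylated together.
- Comparison: the chosen plan sets against the shorter count that it needs only stock reagents, scales freely, carries the outer phenols as benzyl ethers from step 1 and accepts any arylacetic acid. From 15 onward both roads are the same, so the enzymatic road does not help with telling the two acyl groups apart.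

**Alternative 2:** The two aryl ester C–O bonds are traced back to aryl–acyl C–C bonds. The forward key step is a double Baeyer–Villiger oxidation of diketone A4: a peracid adds to each carbonyl and the ring-B carbon migrates, giving pentabenzyl ether A3, which is the same compound as 22.
- Merits: the esters arise exactly where the acyl carbons were placed. No phenol is acylated, so over-acylation and acyl migration are excluded, and an electron-rich aryl group migrates in preference to a primary alkyl group. In freedom from a stoichiometry-controlled acylation this road is better than the chosen one.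
- Weak points: A4 carries two different acyl groups para on a hexasubstituted ring, so the differentiation is only moved to C–C bond formation at the most crowded positions, where it is harder than at oxygen. Each ketone is flanked by two ortho substituents and twisted out of conjugation, which slows peracid addition and weakens the aryl preference. The tetraoxygenated ring and the benzylic positions are themselves oxidisable by peracids. The beta-benzyloxy ketone can eliminate.
- Comparison: the chosen plan reaches 22 by two ordinary O-acylations of a hydroquinone whose neighbours are benzyl ethers, which gives the same positional security with fewer and safer steps. Against the non-statistical ester formation of this road it sets the recycling of 16 in step 10.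

**Alternative 3:** The cut is made inside each outer ring, at the ipso–ortho single bond and the opposite ortho–meta double bond, so rings A and C are grown on a finished ring B. In the forward key step both arms of bis(arylacetaldehyde) A6 add through their alpha carbons to methyl vinyl ketone A7 and the keto aldehydes close by aldol condensation to bis(4-oxocyclohex-2-enyl)arene A5. Dehydrogenation would then give the phenols.
- Merits: the two hindered aryl–aryl bonds are never made by coupling, and the partner is cheap. The para-paired acetal and benzyl ethers of A5 would allow the two oxygen pairs of ring B to be unmasked separately. In that respect it equals the chosen plan, which reaches the same pairing through 14 and 15. Neither distinguishes the two acyl groups within a pair.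
- Weak points: the key step is spent on the two simplest rings, which the chosen plan buys ready-made in 1. Ring B, with four differentiated oxygens and two acetaldehyde arms, must first be made by other means. The two new stereocentres are useless and are erased. Each enone needs a further oxidation beside an electron-rich ring. Doubly ortho-substituted arylacetaldehydes are prone to self-condensation.
- Comparison: the chosen plan builds ring B itself in its key step and is much shorter.

Key step: step 4

Remark on the chemistry: trione 5 is a set of interconverting enol tautomers and is drawn as one enol with a configurationally labile CH centre (both centres become sp2 in 6); 17 is the commercial acid chloride of 3-phenylpropanoic acid.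

## Route

Step 1
Reactants: 1 4-(benzyloxy)phenylacetic acid (two molecules)
Product: 3 1,3-bis[4-(benzyloxy)phenyl]propan-2-one, via keto acid 2 (not isolated)
Conditions: DCC, DMAP (cat.), CH2Cl2, rt
Reagents that add atoms: none
Why: DCC/DMAP-mediated decarboxylative self-condensation of an arylacetic acid (Claisen-type C-acylation): the activated acid acylates the benzylic carbon of a second molecule and keto acid 2 loses carbon dioxide; the reaction is established for alkoxy-substituted phenylacetic acids.

Step 2
Reactants: 3 1,3-bis[4-(benzyloxy)phenyl]propan-2-one; 4 diethyl oxalate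
Product: 5 3,5-bis[4-(benzyloxy)phenyl]cyclopentane-1,2,4-trione (drawn as the enol 4-hydroxy-3,5-diarylcyclopent-3-ene-1,2-dione)
Conditions: NaOEt (2.2 equiv), EtOH, reflux; then 1 M HCl
Reagents that add atoms: none
Why: Double crossed Claisen condensation: each benzylic methylene of 3 is acylated by one ester group of 4, the second acylation closing the five-membered ring; the acidic trione is held as its sodium enolate, which drives both equilibria, and is released on acidification; the diphenyl parent case is classical.

Step 3
Reactants: 5 3,5-bis[4-(benzyloxy)phenyl]cyclopentane-1,2,4-trione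
Product: 6 2,5-bis[4-(benzyloxy)phenyl]-3,4-dimethoxycyclopenta-2,4-dienone
Conditions: HC(OMe)3, MeOH, TsOH·H2O (cat.), 60 °C; brief dilute aqueous acid work-up
Reagents that add atoms: methanol, CO; trimethyl orthoformate, COC(OC)OC
Why: Acid-catalysed vinylogous esterification under equilibrating conditions, the reaction type used to make dialkyl squarates from the parent enediol acid; exchange is reversible, so both methyl groups should settle on the oxalyl oxygens, where each methoxy group is beta to the single carbonyl and the push-pull stabilisation is greatest, and carbon alkylation is impossible by this mechanism.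

Step 4
Reactants: 6 2,5-bis[4-(benzyloxy)phenyl]-3,4-dimethoxycyclopenta-2,4-dienone; 7 vinylene carbonate (1,3-dioxol-2-one)
Product: 9 cis-4,7-bis[4-(benzyloxy)phenyl]-5,6-dimethoxy-3a,7a-dihydro-1,3-benzodioxol-2-one (meso, 3aR,7aS), via bridged ketone 8 (not isolated)
Conditions: 7 (10 equiv), BHT (cat.), 1,2-dichlorobenzene, 170 °C, sealed base-washed tube, argon
Reagents that add atoms: none
Why: A thermal [4+2] cycloaddition of the diene of 6 to the cis double bond of 7, suprafacial on both partners, gives the 7-oxonorbornene 8, which loses carbon monoxide by cheletropic extrusion at the reaction temperature to leave cyclohexa-1,3-diene 9. The closest known reaction type is the Diels–Alder reaction of tetrasubstituted cyclopentadienones with alkenes, vinylene carbonate among them, followed by loss of carbon monoxide. Ring B is closed by the intermolecular cycloaddition itself, which forms C6–C1 and C2–C3 in one concerted event; the one-carbon bridge is transient. The two new stereocentres C1 and C2 are cis because both bonds form on one face of the cis alkene; 9 is meso, and endo or exo approach is immaterial since both bridgeheads become sp2 on extrusion. No regiochemistry arises because both partners are symmetric. Periselectivity, the dienone acting as diene towards 7 and not as diene and dienophile towards itself, is secured by the aryl groups on both diene termini and the two methoxy groups, which block dimerisation. The step needs chemoselectivity for 9 over aromatisation by ionisation of the allylic C–O bond; acid-free glass and an inert solvent serve this, BHT suppresses polymerisation of 7, and any 10 formed by hydrogen transfer to 6 is the product of the next step.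

Step 5
Reactants: 9 cis-4,7-bis[4-(benzyloxy)phenyl]-5,6-dimethoxy-3a,7a-dihydro-1,3-benzodioxol-2-one
Product: 10 4,7-bis[4-(benzyloxy)phenyl]-5,6-dimethoxy-1,3-benzodioxol-2-one
Conditions: DDQ (1.1 equiv), toluene, 0 °C to rt
Reagents that add atoms: none
Why: Dehydrogenation of a cyclohexa-1,3-diene by a high-potential quinone: hydride abstraction from the allylic C1–H gives a pentadienyl cation stabilised by the methoxy and aryl groups, and loss of the C2 proton gives the arene with both oxygens kept; aryl benzyl ethers tolerate DDQ at room temperature.

Step 6
Reactants: 10 4,7-bis[4-(benzyloxy)phenyl]-5,6-dimethoxy-1,3-benzodioxol-2-one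
Product: 11 3,6-bis[4-(benzyloxy)phenyl]-4,5-dimethoxybenzene-1,2-diol
Conditions: K2CO3 (0.2 equiv), MeOH/THF (degassed), rt, argon
Reagents that add atoms: none
Why: Base-catalysed methanolysis (transesterification) of an aryl cyclic carbonate, which is fast because phenoxide is the leaving group; exclusion of air protects the electron-rich catechol.

Step 7
Reactants: 11 3,6-bis[4-(benzyloxy)phenyl]-4,5-dimethoxybenzene-1,2-diol
Product: 14 2,5-dihydroxy-3,6-bis[4-(benzyloxy)phenyl]-1,4-benzoquinone, via ortho-quinone 12 (not isolated), via hydroxy methoxy para-quinone 13 (not isolated)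
Conditions: Ag2O, Na2SO4, THF, rt; filter; then 1 M NaOH, THF/H2O, 0 °C to 60 °C, argon; then 1 M HCl
Reagents that add atoms: sodium hydroxide, [Na+].[OH-]
Why: Ag2O oxidation of a catechol gives ortho-quinone 12, whose methoxy-bearing carbons are vinylogous ester positions; addition–elimination of hydroxide gives, after tautomerisation, para-quinone 13 and then the dianion of 14, so the oxygens end up paired para; alkaline hydrolysis of methoxyquinones is a standard route to 2,5-dihydroxy-1,4-benzoquinones.

Step 8
Reactants: 14 2,5-dihydroxy-3,6-bis[4-(benzyloxy)phenyl]-1,4-benzoquinone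
Product: 15 2,5-bis(benzyloxy)-3,6-bis[4-(benzyloxy)phenyl]-1,4-benzoquinone
Conditions: BnBr (2.5 equiv), K2CO3, DMF, 50 °C
Reagents that add atoms: benzyl bromide, BrCc1ccccc1
Why: Williamson-type O-alkylation of a hydroxyquinone (a vinylogous carboxylic acid) with an active halide; the two enolic oxygens are the only nucleophilic sites, and the ring carbons are fully substituted.

Step 9
Reactants: 15 2,5-bis(benzyloxy)-3,6-bis[4-(benzyloxy)phenyl]-1,4-benzoquinone
Product: 16 2,5-bis(benzyloxy)-3,6-bis[4-(benzyloxy)phenyl]benzene-1,4-diol
Conditions: Na2S2O4, THF/H2O, rt, argon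
Reagents that add atoms: none
Why: Dithionite reduction of a para-quinone to its hydroquinone, fast and selective for the quinone; benzyl ethers are untouched and the air-sensitive product is used directly.

Step 10
Reactants: 16 2,5-bis(benzyloxy)-3,6-bis[4-(benzyloxy)phenyl]benzene-1,4-diol; 17 3-phenylpropanoyl chloride
Product: 18 2,5-bis(benzyloxy)-3,6-bis[4-(benzyloxy)phenyl]-4-hydroxyphenyl 3-phenylpropanoate
Conditions: NaH (1.0 equiv), THF, 0 °C; then inverse addition to 17 (1.05 equiv), THF, −78 °C to rt
Reagents that add atoms: none
Why: Acylation of a phenoxide by an acid chloride: one equivalent of NaH should form mainly the monophenoxide, and inverse addition to cold 17 acylates it before proton exchange can pass the charge to the product, whose remaining neutral hindered phenol does not react without base; recovered 16 and any diester are recycled.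

Step 11
Reactants: 19 ethyl (S)-3-hydroxybutanoate
Product: 20 ethyl (S)-3-(benzyloxy)butanoate
Conditions: benzyl 2,2,2-trichloroacetimidate, TfOH (cat.), CH2Cl2/cyclohexane, 0 °C to rt
Reagents that add atoms: benzyl 2,2,2-trichloroacetimidate, N=C(OCc1ccccc1)C(Cl)(Cl)Cl
Why: Acid-catalysed O-benzylation with a trichloroacetimidate, chosen because basic alkylation of a beta-hydroxy ester risks elimination and retro-aldol cleavage; the C–O bond of the stereocentre is not broken, so the S configuration is retained.

Step 12
Reactants: 20 ethyl (S)-3-(benzyloxy)butanoate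
Product: 21 (S)-3-(benzyloxy)butanoic acid
Conditions: LiOH, THF/H2O, 0 °C to rt; then 1 M HCl
Reagents that add atoms: lithium hydroxide, [Li+].[OH-]
Why: Saponification of an ethyl ester at low temperature; the stereocentre is beta to the carbonyl and not enolisable, and the mild conditions avoid E1cB loss of the benzyloxy group.

Step 13
Reactants: 18 2,5-bis(benzyloxy)-3,6-bis[4-(benzyloxy)phenyl]-4-hydroxyphenyl 3-phenylpropanoate; 21 (S)-3-(benzyloxy)butanoic acid
Product: 22 2,5-bis(benzyloxy)-3,6-bis[4-(benzyloxy)phenyl]-4-(3-phenylpropanoyloxy)phenyl (S)-3-(benzyloxy)butanoate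
Conditions: DCC, DMAP (cat.), CH2Cl2, 0 °C to rt
Reagents that add atoms: none
Why: Steglich esterification: DCC activates the acid and DMAP transfers the acyl group to the hindered phenol; the first ester has no free hydroxyl beside it and stays in place, and the stereocentre is not touched.

Step 14
Reactants: 22 2,5-bis(benzyloxy)-3,6-bis[4-(benzyloxy)phenyl]-4-(3-phenylpropanoyloxy)phenyl (S)-3-(benzyloxy)butanoate
Product: 23 2′-[(S)-3-hydroxybutanoyloxy]-5′-(3-phenylpropanoyloxy)-[1,1′:4′,1″-terphenyl]-3′,4,4″,6′-tetrol (target)
Conditions: H2 (1 atm), Pd/C (10 wt%), EtOAc, rt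
Reagents that add atoms: none
Why: Hydrogenolysis of five benzyl ethers over palladium on carbon under neutral conditions, which aryl esters survive; all hydroxyls appear together in a non-basic medium, so the esters should not migrate and the stereocentre is unaffected.

## Compound list

1 | 4-(benzyloxy)phenylacetic acid | O=C(O)Cc1ccc(OCc2ccccc2)cc1 | starting material
2 | 2,4-bis[4-(benzyloxy)phenyl]-3-oxobutanoic acid (racemic) | O=C(O)C(c1ccc(OCc2ccccc2)cc1)C(=O)Cc3ccc(OCc4ccccc4)cc3 | intermediate (not isolated)
3 | 1,3-bis[4-(benzyloxy)phenyl]propan-2-one | O=C(Cc1ccc(OCc2ccccc2)cc1)Cc3ccc(OCc4ccccc4)cc3 | intermediate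
4 | diethyl oxalate | CCOC(=O)C(=O)OCC | starting material
5 | 3,5-bis[4-(benzyloxy)phenyl]cyclopentane-1,2,4-trione, drawn as 4-hydroxy-3,5-bis[4-(benzyloxy)phenyl]cyclopent-3-ene-1,2-dione (labile CH centre, racemic) | O=C1C(=O)C(c2ccc(OCc3ccccc3)cc2)=C(O)C1c4ccc(OCc5ccccc5)cc4 | intermediate
6 | 2,5-bis[4-(benzyloxy)phenyl]-3,4-dimethoxycyclopenta-2,4-dienone | O=C1C(c2ccc(OCc3ccccc3)cc2)=C(OC)C(OC)=C1c4ccc(OCc5ccccc5)cc4 | intermediate
7 | vinylene carbonate | O=C1OC=CO1 | starting material
8 | 4,7-bis[4-(benzyloxy)phenyl]-5,6-dimethoxy-3a,4,7,7a-tetrahydro-4,7-methano-1,3-benzodioxole-2,8-dione (endo adduct drawn, meso) | O=C1O[C@H]2[C@@H](O1)[C@]3(c4ccc(OCc5ccccc5)cc4)C(=O)[C@@]2(c6ccc(OCc7ccccc7)cc6)C(OC)=C3OC | intermediate (not isolated)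
9 | cis-4,7-bis[4-(benzyloxy)phenyl]-5,6-dimethoxy-3a,7a-dihydro-1,3-benzodioxol-2-one (meso) | O=C1O[C@H]2[C@@H](O1)C(c3ccc(OCc4ccccc4)cc3)=C(OC)C(OC)=C2c5ccc(OCc6ccccc6)cc5 | intermediate
10 | 4,7-bis[4-(benzyloxy)phenyl]-5,6-dimethoxy-1,3-benzodioxol-2-one | O=C1Oc2c(O1)c(-c3ccc(OCc4ccccc4)cc3)c(OC)c(OC)c2-c5ccc(OCc6ccccc6)cc5 | intermediate
11 | 3,6-bis[4-(benzyloxy)phenyl]-4,5-dimethoxybenzene-1,2-diol | Oc1c(O)c(-c2ccc(OCc3ccccc3)cc2)c(OC)c(OC)c1-c4ccc(OCc5ccccc5)cc4 | intermediate
12 | 3,6-bis[4-(benzyloxy)phenyl]-4,5-dimethoxy-1,2-benzoquinone | O=C1C(=O)C(c2ccc(OCc3ccccc3)cc2)=C(OC)C(OC)=C1c4ccc(OCc5ccccc5)cc4 | intermediate (not isolated)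
13 | 2-hydroxy-5-methoxy-3,6-bis[4-(benzyloxy)phenyl]-1,4-benzoquinone | O=C1C(O)=C(c2ccc(OCc3ccccc3)cc2)C(=O)C(OC)=C1c4ccc(OCc5ccccc5)cc4 | intermediate (not isolated)
14 | 2,5-dihydroxy-3,6-bis[4-(benzyloxy)phenyl]-1,4-benzoquinone | O=C1C(O)=C(c2ccc(OCc3ccccc3)cc2)C(=O)C(O)=C1c4ccc(OCc5ccccc5)cc4 | intermediate
15 | 2,5-bis(benzyloxy)-3,6-bis[4-(benzyloxy)phenyl]-1,4-benzoquinone | O=C1C(OCc2ccccc2)=C(c3ccc(OCc4ccccc4)cc3)C(=O)C(OCc5ccccc5)=C1c6ccc(OCc7ccccc7)cc6 | intermediate
16 | 2,5-bis(benzyloxy)-3,6-bis[4-(benzyloxy)phenyl]benzene-1,4-diol | Oc1c(OCc2ccccc2)c(-c3ccc(OCc4ccccc4)cc3)c(O)c(OCc5ccccc5)c1-c6ccc(OCc7ccccc7)cc6 | intermediate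
17 | 3-phenylpropanoyl chloride | O=C(Cl)CCc1ccccc1 | starting material
18 | 2,5-bis(benzyloxy)-3,6-bis[4-(benzyloxy)phenyl]-4-hydroxyphenyl 3-phenylpropanoate | O=C(CCc1ccccc1)Oc2c(OCc3ccccc3)c(-c4ccc(OCc5ccccc5)cc4)c(O)c(OCc6ccccc6)c2-c7ccc(OCc8ccccc8)cc7 | intermediate
19 | ethyl (S)-3-hydroxybutanoate | CCOC(=O)C[C@H](C)O | starting material
20 | ethyl (S)-3-(benzyloxy)butanoate | CCOC(=O)C[C@H](C)OCc1ccccc1 | intermediate
21 | (S)-3-(benzyloxy)butanoic acid | O=C(O)C[C@H](C)OCc1ccccc1 | intermediate
22 | 2,5-bis(benzyloxy)-3,6-bis[4-(benzyloxy)phenyl]-4-(3-phenylpropanoyloxy)phenyl (S)-3-(benzyloxy)butanoate | C[C@H](OCc1ccccc1)CC(=O)Oc2c(OCc3ccccc3)c(-c4ccc(OCc5ccccc5)cc4)c(OC(=O)CCc6ccccc6)c(OCc7ccccc7)c2-c8ccc(OCc9ccccc9)cc8 | intermediate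
23 | 2′-[(S)-3-hydroxybutanoyloxy]-5′-(3-phenylpropanoyloxy)-[1,1′:4′,1″-terphenyl]-3′,4,4″,6′-tetrol | C[C@H](O)CC(=O)Oc1c(O)c(-c2ccc(O)cc2)c(OC(=O)CCc2ccccc2)c(O)c1-c1ccc(O)cc1 | target

## Step count and least certain steps

Total step count: 14. Longest linear sequence: 12 steps (steps 1 to 10, 13 and 14). Steps 11 and 12 are the two-step branch to acid 21.

**Step 4 (key step).** The push-pull dienone may react only slowly as a diene, so that long heating is needed. During that time 9 may aromatise by ionisation of its allylic C–O bond with loss of a ring oxygen, and the dienophile may polymerise. Fallback, setting out from 6: the alkene is replaced by an alkyne at the catechol oxidation level. Heating 6 with di-tert-butoxyethyne (a known, storable ynediol ether) should give the bridged dienone 1,4-bis[4-(benzyloxy)phenyl]-2,3-di-tert-butoxy-5,6-dimethoxybicyclo[2.2.1]hepta-2,5-dien-7-one F1. This extrudes carbon monoxide as it forms and gives the aromatic 1,2-di-tert-butoxy-3,6-bis[4-(benzyloxy)phenyl]-4,5-dimethoxybenzene F2. No dihydro stage exists, so neither elimination nor a separate dehydrogenation can intervene. Cleavage of both tert-butyl ethers with CF3CO2H in CH2Cl2 at 0 °C rejoins the route at catechol 11, bypassing 9 and 10.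

**Step 3.** Etherification may place a methyl group on the central oxygen instead of an oxalyl oxygen, may stop after one exchange, or may ketalise the dienone carbonyl. Fallback, setting out from 5: the enol oxygens are silylated instead. tert-Butyldimethylsilyl triflate and Et3N should give 2,5-bis[4-(benzyloxy)phenyl]-3,4-bis(tert-butyldimethylsilyloxy)cyclopenta-2,4-dienone F3. O-Silylation is reversible under triflate catalysis, so the thermodynamic isomer is reached. Cycloaddition of F3 with 7 under the conditions of step 4 should pass through the endo bridged ketone 4,7-bis[4-(benzyloxy)phenyl]-5,6-bis(tert-butyldimethylsilyloxy)-3a,4,7,7a-tetrahydro-4,7-methano-1,3-benzodioxole-2,8-dione F4 to the cis-dihydrocatechol carbonate cis-4,7-bis[4-(benzyloxy)phenyl]-5,6-bis(tert-butyldimethylsilyloxy)-3a,7a-dihydro-1,3-benzodioxol-2-one F5. DDQ then gives the aromatic carbonate 4,7-bis[4-(benzyloxy)phenyl]-5,6-bis(tert-butyldimethylsilyloxy)-1,3-benzodioxol-2-one F6. K2CO3 in MeOH removes the carbonate and both aryl silyl ethers together to give 3,6-bis[4-(benzyloxy)phenyl]benzene-1,2,4,5-tetrol F7, which is oxidised by air during work-up to 14. The route is rejoined at 14; compounds 6 and 9 to 13 are bypassed and the alkaline hydrolysis of step 7 is not needed.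

**Step 10.** The two hydroxyls of 16 are equivalent. Proton exchange among the phenoxides may compete with acylation, which leads to over-acylation on one molecule and none on another. Fallback, setting out from 16: both hydroxyls are acylated with an excess of 17 and pyridine to the symmetric diester 2,5-bis(benzyloxy)-3,6-bis[4-(benzyloxy)phenyl]-1,4-phenylene bis(3-phenylpropanoate) F8. One ester is then removed with one equivalent of NaOMe in THF at −20 °C. The first cleavage leaves a phenoxide para to the second ester, which deactivates it, and the methoxide is consumed in the act, so the cleavage should stop at 18, where the route is rejoined.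

**Step 7.** The ortho-quinone may undergo ring contraction by a benzilic acid-type rearrangement in alkali. The sequence may also stall after the first exchange, because the anion of the hydroxyquinone resists a second hydroxide addition. Fallback, setting out from 13, which is isolated after the mild first hydrolysis at 0 °C: the remaining methyl group is removed by chloride attack at the methyl carbon instead of hydroxide attack at the ring carbon (LiCl, DMF, 100 °C; a Krapcho-type dealkylation of a vinylogous methyl ester). Acidification gives 14, where the route is rejoined, without exposure of the quinone to hot alkali. No new compound is made.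

## Further compounds

F1 | step 4 | 1,4-bis[4-(benzyloxy)phenyl]-2,3-di-tert-butoxy-5,6-dimethoxybicyclo[2.2.1]hepta-2,5-dien-7-one | O=C1[C@]2(c3ccc(OCc4ccccc4)cc3)C(OC)=C(OC)[C@@]1(c5ccc(OCc6ccccc6)cc5)C(OC(C)(C)C)=C2OC(C)(C)C
F2 | step 4 | 1,2-di-tert-butoxy-3,6-bis[4-(benzyloxy)phenyl]-4,5-dimethoxybenzene | CC(C)(C)Oc1c(OC(C)(C)C)c(-c2ccc(OCc3ccccc3)cc2)c(OC)c(OC)c1-c4ccc(OCc5ccccc5)cc4
F3 | step 3 | 2,5-bis[4-(benzyloxy)phenyl]-3,4-bis(tert-butyldimethylsilyloxy)cyclopenta-2,4-dienone | O=C1C(c2ccc(OCc3ccccc3)cc2)=C(O[Si](C)(C)C(C)(C)C)C(O[Si](C)(C)C(C)(C)C)=C1c4ccc(OCc5ccccc5)cc4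
F4 | step 3 | 4,7-bis[4-(benzyloxy)phenyl]-5,6-bis(tert-butyldimethylsilyloxy)-3a,4,7,7a-tetrahydro-4,7-methano-1,3-benzodioxole-2,8-dione (endo, meso) | O=C1O[C@H]2[C@@H](O1)[C@]3(c4ccc(OCc5ccccc5)cc4)C(=O)[C@@]2(c6ccc(OCc7ccccc7)cc6)C(O[Si](C)(C)C(C)(C)C)=C3O[Si](C)(C)C(C)(C)C
F5 | step 3 | cis-4,7-bis[4-(benzyloxy)phenyl]-5,6-bis(tert-butyldimethylsilyloxy)-3a,7a-dihydro-1,3-benzodioxol-2-one (meso) | O=C1O[C@H]2[C@@H](O1)C(c3ccc(OCc4ccccc4)cc3)=C(O[Si](C)(C)C(C)(C)C)C(O[Si](C)(C)C(C)(C)C)=C2c5ccc(OCc6ccccc6)cc5
F6 | step 3 | 4,7-bis[4-(benzyloxy)phenyl]-5,6-bis(tert-butyldimethylsilyloxy)-1,3-benzodioxol-2-one | O=C1Oc2c(O1)c(-c3ccc(OCc4ccccc4)cc3)c(O[Si](C)(C)C(C)(C)C)c(O[Si](C)(C)C(C)(C)C)c2-c5ccc(OCc6ccccc6)cc5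
F7 | step 3 | 3,6-bis[4-(benzyloxy)phenyl]benzene-1,2,4,5-tetrol | Oc1c(O)c(-c2ccc(OCc3ccccc3)cc2)c(O)c(O)c1-c4ccc(OCc5ccccc5)cc4
F8 | step 10 | 2,5-bis(benzyloxy)-3,6-bis[4-(benzyloxy)phenyl]-1,4-phenylene bis(3-phenylpropanoate) | O=C(CCc1ccccc1)Oc2c(OCc3ccccc3)c(-c4ccc(OCc5ccccc5)cc4)c(OC(=O)CCc6ccccc6)c(OCc7ccccc7)c2-c8ccc(OCc9ccccc9)cc8
F0 | step 7 | none | none
A1 | alternative 1 | atromentin | O=C1C(O)=C(c2ccc(O)cc2)C(=O)C(O)=C1c1ccc(O)cc1
A2 | alternative 1 | 4-hydroxyphenylpyruvic acid | O=C(O)C(=O)Cc1ccc(O)cc1
A3 | alternative 2 | pentabenzyl ether of the target (identical with 22) | C[C@H](OCc1ccccc1)CC(=O)Oc1c(OCc2ccccc2)c(-c2ccc(OCc3ccccc3)cc2)c(OC(=O)CCc2ccccc2)c(OCc2ccccc2)c1-c1ccc(OCc2ccccc2)cc1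
A4 | alternative 2 | (S)-3-(benzyloxy)-1-{2,5-bis(benzyloxy)-3,6-bis[4-(benzyloxy)phenyl]-4-(3-phenylpropanoyl)phenyl}butan-1-one | C[C@H](OCc1ccccc1)CC(=O)c1c(OCc2ccccc2)c(-c2ccc(OCc3ccccc3)cc2)c(C(=O)CCc2ccccc2)c(OCc2ccccc2)c1-c1ccc(OCc2ccccc2)cc1
A5 | alternative 3 | 4,4′-[2,5-bis(benzyloxy)-3,6-bis(methoxymethoxy)-1,4-phenylene]bis(cyclohex-2-en-1-one) (stereoisomer mixture, one isomer drawn) | O=C1C=C[C@@H](CC1)c1c(OCOC)c(OCc2ccccc2)c([C@H]2CCC(=O)C=C2)c(OCOC)c1OCc1ccccc1
A6 | alternative 3 | 2,2′-[2,5-bis(benzyloxy)-3,6-bis(methoxymethoxy)-1,4-phenylene]diacetaldehyde | O=CCc1c(OCOC)c(OCc2ccccc2)c(CC=O)c(OCOC)c1OCc1ccccc1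
A7 | alternative 3 | methyl vinyl ketone | CC(=O)C=C
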